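**Remark.** Atoms carry drimane numbers (ring A: C1–C5 and C10; ring B: C5–C10; C11 on C9, C12 on C8, C13 and C14 on C4, C15 on C10), and β is the face of ring B that bears the C10 methyl group. The target is treated as the open hydroxy acid–aldehyde as drawn; its C11 carboxyl and C12 formyl groups may equilibrate with a cyclic hydroxy lactone, which is a property of the compound and not of the route.

## Analysis of the target

The target is a sesquiterpenoid acid on a drimane carbon skeleton whose decalin is cis-fused: H5 and the C10 methyl group lie on the same face. Ring A is saturated and carries only the C4 gem-dimethyl group, whereas ring B carries every functional group. The four stereocentres C5, C6, C9 and C10 are contiguous around ring B. H5, the C10 methyl, the ester oxygen on C6 and the hydroxyl on C9 are all β, while the C11 carboxyl and the ring A bonds to C1 and C4 are α. O6 and O9 are therefore cis-1,4 across the C7=C8 double bond. C9 and C10 are adjacent fully substituted carbons. The sensitive groups are the C12 enal, the tertiary α-hydroxy acid next to it, the allylic trienoate (prone to isomerisation, deconjugation and oxidation) and the free acid. The difficulties are the cis fusion at a quaternary C10, the dense and differentiated oxidation of ring B (C11 acid beside C12 aldehyde), and the need to bring in the triene last. The strategy rests on the fact that C5–C10 with C12 are the skeleton of (S)-carvone 4: carbonyl carbon = C9, methyl-bearing olefinic carbon = C8 with C12, then C7, C6, the C5 stereocentre, and the α′ carbon = C10. The isopropenyl group of carvone is C4 with C13 and C14, so ring A reduces to a three-carbon chain C1–C3 on C10 that closes onto C4.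

## Retrosynthetic reasoning

**C11 acid.** The free acid of 22 is released last from the 4-methoxybenzyl ester 21. The ester keeps C11 from being activated during acylation of O6, and it is cleaved by alkyl–oxygen fission, so the hindered C11 carbonyl never has to be attacked.

**O6–acyl bond.** 21 is cut at the ester C–O bond into the allylic alcohol 18 and the trienoic acid 19. The triene enters late because it would not survive the oxidations that ring B needs. The forward reaction must acylate the secondary 6-OH and leave the tertiary 9-OH alone, which their steric difference allows.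

**C12 oxidation.** The formyl group of 18 is traced through the silyl ether 17 to the C12 methyl group of 16. Allylic oxidation of a trisubstituted olefin goes to the allylic position on its more substituted carbon, C8. C9 has no hydrogen, so only C12 can react. O6 is silylated so that the secondary allylic alcohol is not oxidised.

**C6–O and C9–O together.** The cis-1,4-diol 15 (parent of 16) is the reduction product of the endoperoxide 14, which comes from a [4+2] photooxygenation of the ring B diene ester 13. Both C–O bonds are cut at once because they are cis and flank C7=C8. The gain is that two stereocentres are set in one step by one facial preference: ring A blocks the α face of the diene.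

**C9–C11.** The ester carbon of 13 is attached by alkoxycarbonylation of the dienyl triflate 12. The triflate is made from the enone 10 through its γ-dienolate 11. This reuses the carvone carbonyl carbon as C9 and creates the ring B diene in the same operation.

**C2=C3.** 10 comes from the dienone 9 by hydrogenation of the isolated ring A olefin.

**C3–C4 (key).** Ring A of 9 is opened at C3–C4. This gives the carvone derivative 8, whose isopropenyl group is the latent C4 cation and whose (Z)-vinylsilane chain on C10 is the nucleophile. The cut is made here because it returns the ring B skeleton of a chiral-pool terpene with the C4 gem-dimethyl group already in place. The forward step must form one C–C bond without creating a stereocentre.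

**C10–C15 and C10–C1.** 8 is the product of two successive enolate alkylations of (S)-carvone 4 at its α′ carbon. The chain comes first (6, from bromide 3, via enolate 5) and methyl second (via enolate 7), so that methyl enters anti to the isopropenyl group and the chain ends up cis to it.

**Chain reagent.** Bromide 3 comes from the (Z)-allylic alcohol 2, made by cis semihydrogenation of the silylpropynol 1.

## Alternatives that were turned down

**Alternative 1:** The disconnection cuts C5–C10 and C8–C9, so both rings come from one acyclic chain: the triene imide A1, a 2-silyloxy diene (C5=C6–C7=C8) tied through C4–C1 to a (Z)-β-methyl enoyl oxazolidinone (C9=C10). Forward, A1 would undergo an intramolecular Diels–Alder reaction under [Cu((S,S)-tBu-box)](SbF6)2, a chelating complex of divalent copper, to give the cis-fused silyl enol ether imide A2.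
- For it: two rings, two bonds and the cis relationship of C5 and C10 arise in one catalytic asymmetric step, and O6 is already present as an enol ether. On convergence and on rings formed per step it is stronger than the chosen route.
- Against it: the dienophile carbon C10 is β,β-disubstituted and the diene terminus C5 is attached to the quaternary C4, so the C5–C10 bond must join two congested carbons under a Lewis acid that activates trisubstituted enoyl imides only weakly. C9 arrives as C–H, so the tertiary hydroxyl must later be placed on an enolate next to C10. The C8 stereocentre is made only to be destroyed when C7=C8 is introduced. The C6 ketone then needs a face-selective reduction. A1 itself needs two geometrically defined trisubstituted olefins and a regiodefined silyl dienol ether.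
- Comparison: the chosen route forms one ring less in its key step, but it takes its absolute configuration from (S)-carvone instead of relying on a catalyst for both enantio- and endo/exo control, and it reaches its cyclisation substrate in four steps.

**Alternative 2:** The disconnection cuts C5–C6 and C9–C10, so ring B is assembled from 3-hydroxy-4-methyl-2-pyrone A3 and 2,4,4-trimethylcyclohex-2-enone A4. Forward, the oxido anion of A3, paired with a chiral bifunctional cinchona amine, would add across the C=C of A4 to give the lactone-bridged bicyclo[2.2.2]octene A5.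
- For it: two simple partners deliver in one step the C9 hydroxyl, C11 at the acid level, the C8 methyl, C7=C8 and an oxygen on C6, with cis fusion guaranteed by the cyclic dienophile. On oxidation-state economy it is clearly stronger; the chosen route spends steps 7 to 11 on the same groups.
- Against it: A4 is a poor dienophile. Its β-carbon C5 is neopentyl (next to C4) and its α-carbon C10 is substituted, so the stepwise Michael–aldol course of the anionic pyrone must form C5–C6 at a shielded carbon and then C9–C10 between two fully substituted carbons. The bridged lactone loses CO2 on heating, so the reaction cannot be forced. A5 has C6 epimeric to the target (O6 is tied to the α-oriented C11), so C6 must be inverted after the lactone is opened. The C1 ketone must be removed next to ring B functionality, and C12 still needs oxidation.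
- Comparison: the chosen route is longer, but each of its bond formations is intramolecular or occurs at an unhindered carbon, and its stereochemistry does not depend on untested catalyst control.

**Alternative 3:** The disconnection cuts C9–C10. Forward, SmI2 (divalent samarium) would reduce the α-keto ester of A6 to the C9 ketyl, which adds 6-exo to C10 of the ring A enone to give the cis-fused hydroxy ester A7 (C2 ketone, C6 ketal).
- For it: the most congested bond of the target is made by a radical addition that tolerates hindrance, and the C9 hydroxyl and C11 ester appear at once at their final oxidation level. On directness at C9 it is stronger than the chosen route.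
- Against it: A6 already contains C5 and C8 as stereocentres. C5 is γ to the ring A enone and can be lost through the dienolate, and C8 is destroyed later. After cyclisation the C2 ketone must be removed, the C6 ketal turned into a 6β-alcohol, C7=C8 introduced and C12 oxidised. The facial course of the ketyl addition is governed by a single ring stereocentre.
- Comparison: the chosen route makes C10 quaternary by enolate alkylation under well-understood control and sets C6 and C9 together by one cycloaddition, which gives a shorter sequence with fewer redox corrections.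

Key step: step 5

## Route

Step 1
Reactants: 1 3-(trimethylsilyl)prop-2-yn-1-ol
Product: 2 (2Z)-3-(trimethylsilyl)prop-2-en-1-ol
Conditions: H2 (1 atm), Ni2B from Ni(OAc)2·4H2O and NaBH4 (cat.), H2NCH2CH2NH2, EtOH, rt
Reagents that add atoms: none
Why: Semihydrogenation of a silylalkyne over amine-poisoned nickel boride delivers both hydrogens syn and stops at the olefin, so the (Z)-vinylsilane should result with the C–Si bond and the alcohol untouched.

Step 2
Reactants: 2 (2Z)-3-(trimethylsilyl)prop-2-en-1-ol
Product: 3 [(1Z)-3-bromoprop-1-en-1-yl]trimethylsilane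
Conditions: CBr4, PPh3, CH2Cl2, 0 °C
Reagents that add atoms: carbon tetrabromide, BrC(Br)(Br)Br
Why: Appel bromination replaces the primary allylic hydroxyl by SN2 at CH2 under neutral conditions, so neither the (Z) geometry nor the vinylsilane should be disturbed.

Step 3
Reactants: 4 (S)-carvone, (5S)-2-methyl-5-(prop-1-en-2-yl)cyclohex-2-en-1-one; 3 [(1Z)-3-bromoprop-1-en-1-yl]trimethylsilane
Product: 6 (5S,6R)-2-methyl-5-(prop-1-en-2-yl)-6-[(2Z)-3-(trimethylsilyl)prop-2-en-1-yl]cyclohex-2-en-1-one (major trans epimer; the 6-epimer is carried along), via carvone lithium dienolate 5 (not isolated)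
Conditions: LiN(iPr)2, THF, −78 °C; then 3, −78 → −20 °C
Reagents that add atoms: none
Why: Kinetic deprotonation of carvone occurs at the α′ carbon (future C10), and the cross-conjugated enolate is C-alkylated by the allylic bromide at its CH2 carbon; the new centre forms mainly trans to the isopropenyl group but is erased by the next enolisation.

Step 4
Reactants: 6 (5S,6R)-2-methyl-5-(prop-1-en-2-yl)-6-[(2Z)-3-(trimethylsilyl)prop-2-en-1-yl]cyclohex-2-en-1-one
Product: 8 (5R,6S)-2,6-dimethyl-5-(prop-1-en-2-yl)-6-[(2Z)-3-(trimethylsilyl)prop-2-en-1-yl]cyclohex-2-en-1-one, via lithium enolate 7 (not isolated)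
Conditions: LiN(iPr)2, THF, −78 → −20 °C; then CH3I, −78 → 0 °C
Reagents that add atoms: iodomethane, CI
Why: Second enolate alkylation at the same carbon: allylic strain in the tetrasubstituted enolate turns the neighbouring isopropenyl group pseudoaxial, so CH3I should enter from the opposite face. Methyl then stands trans and the silylallyl chain cis to the isopropenyl group, which sets C10 of the target.

Step 5
Reactants: 8 (5R,6S)-2,6-dimethyl-5-(prop-1-en-2-yl)-6-[(2Z)-3-(trimethylsilyl)prop-2-en-1-yl]cyclohex-2-en-1-one
Product: 9 (4aR,8aS)-2,5,5,8a-tetramethyl-4a,5,8,8a-tetrahydronaphthalen-1(4H)-one (cis-fused dienone: 5β-H, 10β-CH3, C2=C3, C7=C8, C9 ketone)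
Conditions: CF3SO3H (1.2 equiv), CH2Cl2, −78 → −40 °C; NaHCO3 quench
Reagents that add atoms: none
Why: CF3SO3H protonates the 1,1-disubstituted isopropenyl olefin at its CH2 carbon (Markovnikov) to give the tertiary C4 cation; this olefin is far more nucleophilic than the vinylsilane or the enone. The cation is captured by the silicon-bearing carbon C3 of the (Z)-vinylsilane on C10, forming C3–C4, and the β-silyl cation at C2 loses Me3Si+ (as Me3SiOSO2CF3), which leaves the olefin fixed at C2=C3. The closest known reaction type is the vinylsilane-terminated cation–olefin cyclisation, an ipso substitution of a vinylsilane by a tertiary carbocation. Ring A closes 6-endo-trig with respect to the vinylsilane; the 5-exo mode would need attack through C2 and an α-silyl cation, which silicon disfavours. No stereocentre is created, since C4 carries two methyl groups and C2 and C3 are sp2; the cis fusion follows from C5 (chiral pool) and C10 (step 4), whose substituents C4 and C1 lie on the same face. The (Z) geometry lets the electrophile take the place of silicon with retention, cis to C1, as the six-membered ring demands. The step needs ring closure to outrun proton loss or a 1,2-hydride shift from C5 and protodesilylation; the low temperature, the non-nucleophilic counter-ion and the proximity of the cis chain to the cation should secure this.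

Step 6
Reactants: 9 (4aR,8aS)-2,5,5,8a-tetramethyl-4a,5,8,8a-tetrahydronaphthalen-1(4H)-one
Product: 10 (4aR,8aS)-2,5,5,8a-tetramethyl-4a,5,6,7,8,8a-hexahydronaphthalen-1(4H)-one
Conditions: H2 (1–3 atm), RhCl(PPh3)3 (cat.), benzene/EtOH, rt
Reagents that add atoms: none
Why: Homogeneous hydrogenation with RhCl(PPh3)3 reduces the unconjugated cis-disubstituted C2=C3 olefin and should leave the trisubstituted conjugated C7=C8 alone; no stereocentre is involved.

Step 7
Reactants: 10 (4aR,8aS)-2,5,5,8a-tetramethyl-4a,5,6,7,8,8a-hexahydronaphthalen-1(4H)-one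
Product: 12 (4aR,8aS)-2,5,5,8a-tetramethyl-4a,5,6,7,8,8a-hexahydronaphthalen-1-yl trifluoromethanesulfonate (C6=C7 and C8=C9 diene), via lithium dienolate 11 (not isolated)
Conditions: LiN(iPr)2, THF, −78 °C; then PhN(SO2CF3)2, −78 → 0 °C
Reagents that add atoms: N-phenylbis(trifluoromethanesulfonimide), O=S(=O)(N(c1ccccc1)S(=O)(=O)C(F)(F)F)C(F)(F)F
Why: C10 is quaternary, so the only acidic position of the enone is the γ carbon C6; deprotonation gives the linear dienolate, and O-triflation should give a single dienyl triflate.

Step 8
Reactants: 12 (4aR,8aS)-2,5,5,8a-tetramethyl-4a,5,6,7,8,8a-hexahydronaphthalen-1-yl trifluoromethanesulfonate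
Product: 13 4-methoxybenzyl (4aR,8aS)-2,5,5,8a-tetramethyl-4a,5,6,7,8,8a-hexahydronaphthalene-1-carboxylate
Conditions: CO (1 atm), Pd(OAc)2 (cat.), Ph2P(CH2)3PPh2, Et3N, 4-methoxybenzyl alcohol, DMF, 70 °C
Reagents that add atoms: carbon monoxide, [C-]#[O+]; 4-methoxybenzyl alcohol, COc1ccc(CO)cc1
Why: Alkoxycarbonylation of an alkenyl triflate (oxidative addition to zerovalent palladium, CO insertion, alcoholysis of the acylpalladium) installs C11 at the acid oxidation level; CO is small enough that the insertion should tolerate the tetrasubstituted C9.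

Step 9
Reactants: 13 4-methoxybenzyl (4aR,8aS)-2,5,5,8a-tetramethyl-4a,5,6,7,8,8a-hexahydronaphthalene-1-carboxylate
Product: 15 4-methoxybenzyl (1S,4R,4aR,8aS)-1,4-dihydroxy-2,5,5,8a-tetramethyl-1,4,4a,5,6,7,8,8a-octahydronaphthalene-1-carboxylate (6β,9β-diol), via endoperoxide 14 (not isolated)
Conditions: O2, visible light, 5,10,15,20-tetraphenylporphyrin (cat.), CH2Cl2, −20 °C; then thiourea, MeOH, rt
Reagents that add atoms: dioxygen (photosensitised to its singlet state), O=O
Why: Singlet oxygen adds [4+2] to the s-cis ring B diene. Ring A (C1 and C4) covers the α face, so the O–O bridge should form between C6 and C9 on the β face beside the C10 methyl and H5. Thiourea then cleaves the O–O bond to the cis-2-ene-1,4-diol, so both carbinol centres are set at once.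

Step 10
Reactants: 15 4-methoxybenzyl (1S,4R,4aR,8aS)-1,4-dihydroxy-2,5,5,8a-tetramethyl-1,4,4a,5,6,7,8,8a-octahydronaphthalene-1-carboxylate
Product: 16 4-methoxybenzyl (1S,4R,4aR,8aS)-4-[(tert-butyldimethylsilyl)oxy]-1-hydroxy-2,5,5,8a-tetramethyl-1,4,4a,5,6,7,8,8a-octahydronaphthalene-1-carboxylate
Conditions: tBuMe2SiOSO2CF3 (1.05 equiv), 2,6-lutidine, CH2Cl2, −78 °C
Reagents that add atoms: tert-butyldimethylsilyl trifluoromethanesulfonate, CC(C)(C)[Si](C)(C)OS(=O)(=O)C(F)(F)F
Why: Silylation should distinguish the secondary allylic 6-OH from the tertiary 9-OH, which is flanked by the quaternary C10 and the ester; the silyl ether protects O6 from oxidation in the next step.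

Step 11
Reactants: 16 4-methoxybenzyl (1S,4R,4aR,8aS)-4-[(tert-butyldimethylsilyl)oxy]-1-hydroxy-2,5,5,8a-tetramethyl-1,4,4a,5,6,7,8,8a-octahydronaphthalene-1-carboxylate
Product: 17 4-methoxybenzyl (1R,4R,4aR,8aS)-4-[(tert-butyldimethylsilyl)oxy]-2-formyl-1-hydroxy-5,5,8a-trimethyl-1,4,4a,5,6,7,8,8a-octahydronaphthalene-1-carboxylate
Conditions: SeO2 (2 equiv), 1,4-dioxane, 80 °C
Reagents that add atoms: selenium dioxide, O=[Se]=O
Why: Riley allylic oxidation: the ene reaction of SeO2 at C7=C8 places selenium on the less substituted C7 and takes hydrogen from an allylic group on C8; C9 is fully substituted, so only the C12 methyl can react. The [2,3] shift and further oxidation should then give the enal without moving the double bond.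

Step 12
Reactants: 17 4-methoxybenzyl (1R,4R,4aR,8aS)-4-[(tert-butyldimethylsilyl)oxy]-2-formyl-1-hydroxy-5,5,8a-trimethyl-1,4,4a,5,6,7,8,8a-octahydronaphthalene-1-carboxylate
Product: 18 4-methoxybenzyl (1R,4R,4aR,8aS)-2-formyl-1,4-dihydroxy-5,5,8a-trimethyl-1,4,4a,5,6,7,8,8a-octahydronaphthalene-1-carboxylate
Conditions: HF·pyridine, pyridine, THF, 0 °C → rt
Reagents that add atoms: none
Why: Buffered fluoride cleaves the Si–O bond and should leave the enal, the benzylic ester and the tertiary alcohol alone; O6 and C12 are trans across C7=C8, so no lactol can form.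

Step 13
Reactants: 18 4-methoxybenzyl (1R,4R,4aR,8aS)-2-formyl-1,4-dihydroxy-5,5,8a-trimethyl-1,4,4a,5,6,7,8,8a-octahydronaphthalene-1-carboxylate; 19 (2E,4E,6E)-octa-2,4,6-trienoic acid
Product: 21 4-methoxybenzyl (1R,4R,4aR,8aS)-2-formyl-1-hydroxy-5,5,8a-trimethyl-4-{[(2E,4E,6E)-octa-2,4,6-trienoyl]oxy}-1,4,4a,5,6,7,8,8a-octahydronaphthalene-1-carboxylate, via trienoic trichlorobenzoic anhydride 20 (not isolated)
Conditions: 19, 2,4,6-trichlorobenzoyl chloride, Et3N, toluene, rt; then 18, DMAP, toluene, rt
Reagents that add atoms: none
Why: Yamaguchi esterification: DMAP attacks the less hindered trienoyl carbonyl of the mixed anhydride, and the acylpyridinium should acylate the secondary 6-OH; the tertiary 9-OH between two fully substituted carbons does not compete, and the C6 configuration is untouched.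

Step 14
Reactants: 21 4-methoxybenzyl (1R,4R,4aR,8aS)-2-formyl-1-hydroxy-5,5,8a-trimethyl-4-{[(2E,4E,6E)-octa-2,4,6-trienoyl]oxy}-1,4,4a,5,6,7,8,8a-octahydronaphthalene-1-carboxylate
Product: 22 (1R,4R,4aR,8aS)-2-formyl-1-hydroxy-5,5,8a-trimethyl-4-{[(2E,4E,6E)-octa-2,4,6-trienoyl]oxy}-1,4,4a,5,6,7,8,8a-octahydronaphthalene-1-carboxylic acid (target)
Conditions: CF3CO2H, anisole, CH2Cl2, 0 °C
Reagents that add atoms: none
Why: Acidolysis of a 4-methoxybenzyl ester goes by alkyl–oxygen cleavage through the stabilised benzylic cation, which anisole traps, so the hindered C11 carbonyl is not attacked. The C6 ester and the C9 alcohol should not ionise, because any cation there is destabilised by the formyl and carboxyl groups.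

## Compound list

1 | 3-(trimethylsilyl)prop-2-yn-1-ol | C[Si](C)(C)C#CCO | starting material
2 | (2Z)-3-(trimethylsilyl)prop-2-en-1-ol | C[Si](C)(C)/C=C\CO | intermediate
3 | [(1Z)-3-bromoprop-1-en-1-yl]trimethylsilane | C[Si](C)(C)/C=C\CBr | intermediate
4 | (S)-carvone | CC1=CC[C@@H](CC1=O)C(C)=C | starting material
5 | carvone lithium dienolate (α′ enolate) | C1C=C(C)C(O[Li])=C[C@H]1C(C)=C | intermediate (not isolated)
6 | (5S,6R)-2-methyl-5-(prop-1-en-2-yl)-6-[(2Z)-3-(trimethylsilyl)prop-2-en-1-yl]cyclohex-2-en-1-one (major trans epimer) | C1C=C(C)C(=O)[C@H](C/C=C\[Si](C)(C)C)[C@H]1C(C)=C | intermediate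
7 | lithium enolate of 6 | C1C=C(C)C(O[Li])=C(C/C=C\[Si](C)(C)C)[C@H]1C(C)=C | intermediate (not isolated)
8 | (5R,6S)-2,6-dimethyl-5-(prop-1-en-2-yl)-6-[(2Z)-3-(trimethylsilyl)prop-2-en-1-yl]cyclohex-2-en-1-one | C1C=C(C)C(=O)[C@@](C)(C/C=C\[Si](C)(C)C)[C@H]1C(C)=C | intermediate
9 | (4aR,8aS)-2,5,5,8a-tetramethyl-4a,5,8,8a-tetrahydronaphthalen-1(4H)-one | C1C=C(C)C(=O)[C@@]2(C)CC=CC(C)(C)[C@@H]12 | intermediate
10 | (4aR,8aS)-2,5,5,8a-tetramethyl-4a,5,6,7,8,8a-hexahydronaphthalen-1(4H)-one | C1C=C(C)C(=O)[C@@]2(C)CCCC(C)(C)[C@@H]12 | intermediate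
11 | lithium dienolate of 10 (γ-deprotonated) | C1=CC(C)=C(O[Li])[C@@]2(C)CCCC(C)(C)[C@@H]12 | intermediate (not isolated)
12 | (4aR,8aS)-2,5,5,8a-tetramethyl-4a,5,6,7,8,8a-hexahydronaphthalen-1-yl trifluoromethanesulfonate | C1=CC(C)=C(OS(=O)(=O)C(F)(F)F)[C@@]2(C)CCCC(C)(C)[C@@H]12 | intermediate
13 | 4-methoxybenzyl (4aR,8aS)-2,5,5,8a-tetramethyl-4a,5,6,7,8,8a-hexahydronaphthalene-1-carboxylate | C1=CC(C)=C(C(=O)OCc3ccc(OC)cc3)[C@@]2(C)CCCC(C)(C)[C@@H]12 | intermediate
14 | 4-methoxybenzyl (1S,4R,4aR,8aS)-1,4-epidioxy-2,5,5,8a-tetramethyl-1,4,4a,5,6,7,8,8a-octahydronaphthalene-1-carboxylate (6β,9β-endoperoxide) | O3[C@@H]1C=C(C)[C@@](O3)(C(=O)OCc4ccc(OC)cc4)[C@@]2(C)CCCC(C)(C)[C@@H]12 | intermediate (not isolated)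
15 | 4-methoxybenzyl (1S,4R,4aR,8aS)-1,4-dihydroxy-2,5,5,8a-tetramethyl-1,4,4a,5,6,7,8,8a-octahydronaphthalene-1-carboxylate | O[C@@H]1C=C(C)[C@@](O)(C(=O)OCc3ccc(OC)cc3)[C@@]2(C)CCCC(C)(C)[C@@H]12 | intermediate
16 | 4-methoxybenzyl (1S,4R,4aR,8aS)-4-[(tert-butyldimethylsilyl)oxy]-1-hydroxy-2,5,5,8a-tetramethyl-1,4,4a,5,6,7,8,8a-octahydronaphthalene-1-carboxylate | CC(C)(C)[Si](C)(C)O[C@@H]1C=C(C)[C@@](O)(C(=O)OCc3ccc(OC)cc3)[C@@]2(C)CCCC(C)(C)[C@@H]12 | intermediate
17 | 4-methoxybenzyl (1R,4R,4aR,8aS)-4-[(tert-butyldimethylsilyl)oxy]-2-formyl-1-hydroxy-5,5,8a-trimethyl-1,4,4a,5,6,7,8,8a-octahydronaphthalene-1-carboxylate | CC(C)(C)[Si](C)(C)O[C@@H]1C=C(C=O)[C@@](O)(C(=O)OCc3ccc(OC)cc3)[C@@]2(C)CCCC(C)(C)[C@@H]12 | intermediate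
18 | 4-methoxybenzyl (1R,4R,4aR,8aS)-2-formyl-1,4-dihydroxy-5,5,8a-trimethyl-1,4,4a,5,6,7,8,8a-octahydronaphthalene-1-carboxylate | O[C@@H]1C=C(C=O)[C@@](O)(C(=O)OCc3ccc(OC)cc3)[C@@]2(C)CCCC(C)(C)[C@@H]12 | intermediate
19 | (2E,4E,6E)-octa-2,4,6-trienoic acid | C/C=C/C=C/C=C/C(=O)O | starting material
20 | (2E,4E,6E)-octa-2,4,6-trienoic 2,4,6-trichlorobenzoic anhydride | C/C=C/C=C/C=C/C(=O)OC(=O)c1c(Cl)cc(Cl)cc1Cl | intermediate (not isolated)
21 | 4-methoxybenzyl (1R,4R,4aR,8aS)-2-formyl-1-hydroxy-5,5,8a-trimethyl-4-{[(2E,4E,6E)-octa-2,4,6-trienoyl]oxy}-1,4,4a,5,6,7,8,8a-octahydronaphthalene-1-carboxylate | C/C=C/C=C/C=C/C(=O)O[C@@H]1C=C(C=O)[C@@](O)(C(=O)OCc3ccc(OC)cc3)[C@@]2(C)CCCC(C)(C)[C@@H]12 | intermediate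
22 | (1R,4R,4aR,8aS)-2-formyl-1-hydroxy-5,5,8a-trimethyl-4-{[(2E,4E,6E)-octa-2,4,6-trienoyl]oxy}-1,4,4a,5,6,7,8,8a-octahydronaphthalene-1-carboxylic acid | C/C=C/C=C/C=C/C(=O)O[C@@H]1C=C(C=O)[C@@](O)(C(=O)O)[C@@]2(C)CCCC(C)(C)[C@@H]12 | target

## Step count and least certain steps

Total: 14 steps. Longest linear sequence: 14 steps (1 → 22 through steps 1–14); 12 steps from (S)-carvone 4.

**Step 5 (key step).** The most likely failure is loss of the C5 configuration before ring closure: proton loss from C5 to the isopropylidene isomer with reprotonation, or a 1,2-hydride shift from C5 to C4. Protodesilylation of the vinylsilane by the strong acid is the second risk. Both arise because the cation is generated reversibly in a medium that contains free CF3SO3H.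
Fallback: separate cation generation from the Brønsted acid. It sets out from 8 and returns at 9. Dry HCl in CH2Cl2 at −78 °C should add to the isopropenyl group to give the tertiary chloride F1. Ionisation of F1 with AgOSO2CF3 in the presence of 2,6-di-tert-butyl-4-methylpyridine at −40 °C would then form the C4 cation irreversibly in a buffered, proton-free medium, and the same vinylsilane capture would give 9.

**Step 9.** The ester on the diene terminus lowers its reactivity towards singlet oxygen, so the ene reaction (hydrogen abstraction from the C12 methyl or from C5) may compete with the [4+2] addition and give allylic hydroperoxides.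
Fallback: introduce the two oxygens one after the other. It sets out from 10 and returns at 16.
- tBuMe2SiOSO2CF3/Et3N would convert 10 into the silyl dienol ether F2.
- Peracid oxidation of F2 at its terminal C6=C7 bond, anti to C4, should give the 6β-hydroxy enone F3.
- Silylation of F3 would give the silyl ether F4.
- Methylenation of F4 with Cp2Ti(μ-Cl)(μ-CH2)AlMe2 would give the 9-methylene diene F5.
- OsO4 (cat.) with N-methylmorpholine N-oxide should dihydroxylate the exocyclic olefin of F5 from the β face (C1 is pseudoaxial on the α face) to give the 9β,11-diol F6.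
- SO3·pyridine/DMSO would oxidise F6 to the hydroxy aldehyde F7, and NaClO2 would take F7 to the hydroxy acid F8.
- Alkylation of F8 with 4-methoxybenzyl chloride and Cs2CO3 returns to 16.

**Step 11.** The transient C12 alcohol may transesterify onto the neighbouring C11 ester and close the five-membered lactone before it is oxidised further. The ene reaction itself may also be slow, because C7=C8 is flanked by two oxygenated carbons.
Fallback: use the lactone instead of avoiding it. It sets out from 16 and returns at 17. Catalytic SeO2 with tBuOOH in CH2Cl2 would be run to the alcohol stage and the product allowed to close to the 11,12-lactone F9. LiOH in aqueous THF would open F9 to the lithium salt F10 of the 12-hydroxy acid. Oxidation of the allylic alcohol of F10 with TEMPO/NaOCl at pH 9, where the carboxylate cannot relactonise, would give the 12-oxo acid F11. Alkylation of F11 with 4-methoxybenzyl chloride and Cs2CO3 gives 17.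

**Step 13.** The activated trienoate can lose a proton from its terminal methyl group through the conjugated chain, which leads to deconjugated or isomerised esters, and acylation of the hindered 6-OH may be slow enough for this to matter.
Fallback: build the triene after the ester bond. It sets out from 18 and returns at 21. Acylation of 18 with (2E)-3-iodoprop-2-enoic acid (carbodiimide, DMAP), which has no such acidic position, would give the iodoacrylate F12. Stille coupling of F12 with tributyl[(1E,3E)-penta-1,3-dien-1-yl]stannane under PdCl2(MeCN)2 in DMF at rt should then form the C3–C4 bond of the trienoate with retention of both geometries and give 21.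

## Further compounds

F1 | step 5 | tertiary chloride from HCl addition to the isopropenyl group of 8 | C1C=C(C)C(=O)[C@@](C)(C/C=C\[Si](C)(C)C)[C@H]1C(C)(C)Cl
F2 | step 9 | tert-butyldimethylsilyl dienol ether of 10 (C6=C7, C8=C9) | C1=CC(C)=C(O[Si](C)(C)C(C)(C)C)[C@@]2(C)CCCC(C)(C)[C@@H]12
F3 | step 9 | 6β-hydroxy enone | O[C@@H]1C=C(C)C(=O)[C@@]2(C)CCCC(C)(C)[C@@H]12
F4 | step 9 | 6β-silyloxy enone | CC(C)(C)[Si](C)(C)O[C@@H]1C=C(C)C(=O)[C@@]2(C)CCCC(C)(C)[C@@H]12
F5 | step 9 | 6β-silyloxy 9-methylene diene | CC(C)(C)[Si](C)(C)O[C@@H]1C=C(C)C(=C)[C@@]2(C)CCCC(C)(C)[C@@H]12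
F6 | step 9 | 6β-silyloxy 9β,11-diol | CC(C)(C)[Si](C)(C)O[C@@H]1C=C(C)[C@@](O)(CO)[C@@]2(C)CCCC(C)(C)[C@@H]12
F7 | step 9 | 6β-silyloxy 9β-hydroxy 11-aldehyde | CC(C)(C)[Si](C)(C)O[C@@H]1C=C(C)[C@@](O)(C=O)[C@@]2(C)CCCC(C)(C)[C@@H]12
F8 | step 9 | 6β-silyloxy 9β-hydroxy 11-oic acid | CC(C)(C)[Si](C)(C)O[C@@H]1C=C(C)[C@@](O)(C(=O)O)[C@@]2(C)CCCC(C)(C)[C@@H]12
F9 | step 11 | 6β-silyloxy 9β-hydroxy 11,12-lactone | CC(C)(C)[Si](C)(C)O[C@@H]1C=C3COC(=O)[C@@]3(O)[C@@]2(C)CCCC(C)(C)[C@@H]12
F10 | step 11 | lithium salt of the 6β-silyloxy 9β,12-dihydroxy 11-oic acid | CC(C)(C)[Si](C)(C)O[C@@H]1C=C(CO)[C@@](O)(C(=O)[O-])[C@@]2(C)CCCC(C)(C)[C@@H]12.[Li+]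
F11 | step 11 | 6β-silyloxy 9β-hydroxy 12-oxo 11-oic acid | CC(C)(C)[Si](C)(C)O[C@@H]1C=C(C=O)[C@@](O)(C(=O)O)[C@@]2(C)CCCC(C)(C)[C@@H]12
F12 | step 13 | (2E)-3-iodoprop-2-enoate of 18 at O6 | I/C=C/C(=O)O[C@@H]1C=C(C=O)[C@@](O)(C(=O)OCc3ccc(OC)cc3)[C@@]2(C)CCCC(C)(C)[C@@H]12
A1 | alternative 1 | 3-[(2Z,8Z,10E)-9-[(tert-butyldimethylsilyl)oxy]-3,7,7-trimethyldodeca-2,8,10-trienoyl]-1,3-oxazolidin-2-one (triene imide) | C/C=C/C(O[Si](C)(C)C(C)(C)C)=C/C(C)(C)CCC/C(C)=C\C(=O)N1CCOC1=O
A2 | alternative 1 | cis-fused silyl enol ether imide (cycloadduct) | C1(O[Si](C)(C)C(C)(C)C)=C[C@@H](C)[C@@H](C(=O)N3CCOC3=O)[C@@]2(C)CCCC(C)(C)[C@@H]12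
A3 | alternative 2 | 3-hydroxy-4-methyl-2H-pyran-2-one | Cc1ccoc(=O)c1O
A4 | alternative 2 | 2,4,4-trimethylcyclohex-2-en-1-one | CC1=CC(C)(C)CCC1=O
A5 | alternative 2 | lactone-bridged bicyclo[2.2.2]octene adduct (C11–O6 lactone, C1 ketone, 9-OH) | O3[C@H]1C=C(C)[C@@](O)(C3=O)[C@@]2(C)C(=O)CCC(C)(C)[C@@H]12
A6 | alternative 3 | 2-(trimethylsilyl)ethyl α-keto ester tethered through the C6 ketal to C5 of a 3,5,5-trimethylcyclohex-2-enone | O1CCOC1(C[C@@H](C)C(=O)C(=O)OCC[Si](C)(C)C)[C@H]2C(C)=CC(=O)CC2(C)C
A7 | alternative 3 | cis-fused hydroxy ester with C2 ketone and C6 ketal | O1CCOC13C[C@@H](C)[C@@](O)(C(=O)OCC[Si](C)(C)C)[C@@]2(C)CC(=O)CC(C)(C)[C@@H]32
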